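## Structural features

The target is an abietane diterpenoid (abietane numbering throughout: C1–C3 ring-A methylenes, C4 carrying methyl C18 and carbonyl C19, C5/C10 the A/B fusion, C6/C7 in ring B, C8–C14 ring C, C20 the oxymethylene on C10). Ring C is a fully substituted 1,4-benzoquinone (C11 and C14 carbonyls, acetoxy on C12, isopropyl on C13), ring B carries a C6=C7 alkene conjugated with it, and ring A is saturated. A δ-lactone links C19 on C4 to C20 on C10, so ring A and the lactone form a 2-oxabicyclo[3.3.1]nonan-3-one with C19 and C20 1,3-diaxial on the β face. The three stereocentres are contiguous: C4 (S, quaternary, methyl α), C5 (R, hydrogen α, trans to C20) and C10 (R, quaternary). The fragile groups are the enol acetate on the quinone, the quinone itself, and the C5 hydrogen, which is allylic and vinylogously acidified by the quinone; all three argue for unmasking ring C last. The real difficulty is the C4–C5–C10 triad with two quaternary centres under the lactone bridge, not the arene. The feature exploited is that the chain C10–C20–O–C19–C4 ends in the bond C4–C5. An ester on the C20 alcohol of a C10-quaternary 1,4-dihydronaphthalene therefore places a C4 radical within 6-exo reach of C5 of the C5=C6 alkene, relays the configuration of C10 to C5, and leaves a leaving group on C6 for the later C6=C7 alkene.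

## Logic of the disconnections

30 ⇒ 29. The O12–acetyl bond is cut first because the enol ester is the most base- and nucleophile-sensitive group. The gain is one labile group fewer; the demand is only that the single acidic hydroxyl of 29 is acylated under mild conditions.

29 ⇒ 28 ⇒ 27. O12–H goes back to O12–CH3, and the C11 and C14 carbonyls go back to aryl methyl ethers. As a tris(methyl ether), ring C is inert to the dissolving-metal, hydride, radical and enolate steps that precede. The forward oxidation must pick the para pair C11/C14 and spare the C6=C7 alkene; the ether cleavage must not touch the lactone or C5.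

27 ⇒ 25. The C3–C4 bond of ring A is cut, since C4 is α to the lactone carbonyl and C3 is the end of a three-carbon chain on C10. This removes ring A and the quaternary stereocentre C4, which becomes an epimerisable CH needing no control. The forward enolate must C-alkylate within the molecule; the bridged geometry then fixes C4.

25 ⇒ 24 ⇒ 23. The C3–Br bond is traced to a C3 silyl ether and the C6=C7 alkene to a C6 bromide. A silyl ether is carried because a C3 halide would not survive the hydride reduction leading to 18 or the adjacent C20 alkoxide formed there. The C6 bromide costs nothing, being what the atom transfer leaves behind. The elimination must go toward benzylic C7, not toward C5.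

23 ⇒ 20. The C4–C5 and C6–Br bonds are cut (key disconnection). This removes the lactone ring and the C5 stereocentre and leaves C10 as the only stereocentre that must be made. The forward step must close 6-exo on the face of ring B that carries C20.

20 ⇒ 18 + 19. The C19–O ester bond is cut; the forward step is a simple acylation of a neopentyl alcohol, and either bromide epimer serves.

18 ⇒ 17 ⇒ 14 + 15. The C20 alcohol is traced to the C20 amide, and the C10–C1 bond is cut with rearomatisation of ring B. One reductive alkylation then creates quaternary C10, the C5=C6 alkene and the C7 methylene together, with the auxiliary on C20 choosing the face. The demands are facial selectivity, reduction of only the amide-bearing ring, and a reductant able to cleave a very hindered tertiary amide to the alcohol.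

14 ⇒ 13 ⇒ 11 + 12. The C6–H/C7–H pair is restored and the C10–C20 and C20–N bonds are cut. A one-carbon carbonyl insertion attaches both the future C20 and the auxiliary to the enol derivative 11 in one step, so no free naphthoic acid is made.

11 ⇒ 9 ⇒ 8 ⇒ 7 ⇒ 5 + 6. The enol O–S bond, the C9–C10 bond, the C7 carbonyl and the C7–C8 bond are cut in turn. The four carbons C7, C6, C5 and C10 come from 6 by two Friedel–Crafts bonds. The first acylation must go to the position para to one methoxy group and ortho to another (future C8); the second closure then has only one site.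

5 ⇒ 4 ⇒ 1 + 2. The aryl–isopropyl bond is cut. The position of 1 between two methoxy groups is the most acidic, so metalation and addition to 2 place the three-carbon unit where no electrophilic substitution would.

## Other disconnections considered

Alternative 1: The cut runs through C5–C10 and C6–C7 and removes rings A and B together. It leads to benzocyclobutene A1, whose four-membered ring holds C7 and an ester-bearing C10 and whose side chain ends in a vinyl group on a preformed quaternary C4 (methyl, nitrile). Heating A1 to about 180 °C should open the cyclobutene to the ortho-quinodimethane, which would add to the vinyl group to give the trans-fused tricycle A2 with the C20 ester and C19 nitrile both axial.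
- In its favour: two rings, two C–C bonds and the C5/C10 relationship in one reagent-free step; trans fusion is the normal outcome of this reaction type; C4 is already quaternary; C20 arrives at the carboxyl level.
- Against it here: the absolute configuration must be built into an acyclic quaternary nitrile. The relay from C4 to C10 rests on a small preference for an axial nitrile over an axial methyl group. A benzocyclobutene on a hexasubstituted arene is laborious. The hindered nitrile must later become the lactone carbonyl. Ring B emerges saturated, so the C6=C7 alkene needs a separate dehydrogenation.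
- Comparison: on structure the alternative is the better in bond-forming economy of its key step and the equal of the chosen plan in giving the C5 hydrogen trans to C20. It is weaker in stereochemical security, because the chosen plan relays chirality through a short tether. On mechanism it needs no catalyst but a much higher temperature. In step count it is expected to be about equal or slightly longer once A1 is counted.

Alternative 2: The cut is the C20–O bond, traced to a C20–H bond of podocarpic acid A3, which already has rings A–C and C4, C5 and C10 in the required configuration. After esterification, isopropylation at C13, hydroxylation at C11 and protection of O12, the diethylhydrosilyl ether A4 would undergo iridium-catalysed dehydrogenative silylation of a C20–H bond to give the oxasilacycle A5. Oxidation of the C–Si bond and lactonisation onto the C19 ester would follow.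
- In its favour: no stereocentre has to be created and enantiopurity comes from the chiral pool; on stereochemistry this alternative is better than the chosen plan.
- Against it here: the arene of A3 needs oxygen at C11 (next to the ring fusion) and later at C14. The silylation must close a six-membered ring from a phenol-derived silyl ether onto a neopentyl methyl group, beyond the five-membered closures from aliphatic alcohols that are well established, with the C1 methylene as a competitor. The C6=C7 alkene still has to be introduced late. A3 is costly.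
- Comparison: structurally superior at the outset and equal in final redox manipulations. Mechanistically it stakes the route on a C–H functionalisation outside its proven scope, where the chosen key step is an established radical atom transfer. Step count is expected to be similar or slightly lower if the arene chemistry is efficient.

Alternative 3: The cut is C5–C6, leading to cyclohexadienone A6 (aryl and benzyloxymethyl on the future C10, arylacetaldehyde arm as the future C7–C6). A chiral triazolylidene carbene would convert the aldehyde into an acyl anion equivalent that adds to C5 of one enantiotopic enone arm, closing ring B and giving diketone A7.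
- In its favour: C10 is set by a catalyst, not by a stoichiometric auxiliary (better than the chosen plan on this count), and the C6 ketone is a handle for the C6=C7 alkene.
- Against it here: the tether forces the new C5–C6 bond cis to the aryl group, so the C5 hydrogen is cis to C20, the wrong relative configuration. Correction would rely on epimerisation through the C6 enolate with an uncertain equilibrium. Ring A has neither C4 substituent, so methyl and carboxyl must be added at C4 with control, the C3 oxygen removed and C1=C2 reduced. A6 is itself hard to reach, and an enolisable arylacetaldehyde is prone to aldol side reactions.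
- Comparison: better on the origin of chirality, worse on C5 and C4 (in the chosen plan C5 follows from the tether and C4 from the bicyclic constraint), comparable mechanistic reliability for the key step alone, and clearly longer after it.

Key step: step 12

Assumption: in step 9 the auxiliary is taken to steer the alkyl iodide to one enolate face; of the two equally available enantiomers of the amine, the one that makes C10 (R) is used from step 7 onward.

## Route

Step 1
Reactants: 1 1,2,4-trimethoxybenzene; 2 acetone
Product: 4 2-(2,3,6-trimethoxyphenyl)propan-2-ol, via aryllithium 3 (not isolated)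
Conditions: n-BuLi, TMEDA, THF, 0 °C; acetone, −78 °C → rt; H2O
Reagents that add atoms: none
Why: Directed ortho-metalation removes the hydrogen flanked by two methoxy groups, and the aryllithium adds 1,2 to acetone.

Step 2
Reactants: 4 2-(2,3,6-trimethoxyphenyl)propan-2-ol
Product: 5 1,2,4-trimethoxy-3-(propan-2-yl)benzene
Conditions: Et3SiH, CF3CO2H, CH2Cl2, 0 °C → rt
Reagents that add atoms: none
Why: Ionic hydrogenation: the acid ionises the tertiary benzylic alcohol and the silane delivers hydride to the cation.

Step 3
Reactants: 5 1,2,4-trimethoxy-3-(propan-2-yl)benzene; 6 succinic anhydride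
Product: 7 4-oxo-4-[2,4,5-trimethoxy-3-(propan-2-yl)phenyl]butanoic acid
Conditions: AlCl3, CH2Cl2/MeNO2, 0 °C; aq. HCl
Reagents that add atoms: none
Why: Friedel–Crafts acylation (first stage of a Haworth sequence) should go to the free position ortho to one methoxy group and para to another, the future C8; the low temperature limits Lewis-acid cleavage of the ortho ether.

Step 4
Reactants: 7 4-oxo-4-[2,4,5-trimethoxy-3-(propan-2-yl)phenyl]butanoic acid
Product: 8 4-[2,4,5-trimethoxy-3-(propan-2-yl)phenyl]butanoic acid
Conditions: Et3SiH, CF3CO2H, rt → 50 °C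
Reagents that add atoms: none
Why: Ionic hydrogenation of an electron-rich aryl ketone to the methylene; the carboxylic acid is not reduced.

Step 5
Reactants: 8 4-[2,4,5-trimethoxy-3-(propan-2-yl)phenyl]butanoic acid
Product: 9 5,7,8-trimethoxy-6-(propan-2-yl)-3,4-dihydronaphthalen-1(2H)-one
Conditions: P2O5, MeSO3H, rt
Reagents that add atoms: none
Why: Intramolecular Friedel–Crafts acylation at the only free ring position, activated by its ortho methoxy group, closes ring B with C10 as the carbonyl carbon.

Step 6
Reactants: 9 5,7,8-trimethoxy-6-(propan-2-yl)-3,4-dihydronaphthalen-1(2H)-one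
Product: 11 5,7,8-trimethoxy-6-(propan-2-yl)-3,4-dihydronaphthalen-1-yl trifluoromethanesulfonate, via potassium enolate 10 (not isolated)
Conditions: KN(SiMe3)2, THF, −78 °C; PhNTf2, −78 → 0 °C
Reagents that add atoms: N-phenylbis(trifluoromethanesulfonimide), O=S(=O)(N(c1ccccc1)S(=O)(=O)C(F)(F)F)C(F)(F)F
Why: Enolisation can occur only toward C5, and O-sulfonylation of the enolate gives the enol triflate.

Step 7
Reactants: 11 5,7,8-trimethoxy-6-(propan-2-yl)-3,4-dihydronaphthalen-1-yl trifluoromethanesulfonate; 12 2-(methoxymethyl)pyrrolidine (of the enantiomeric series that gives 10R in step 9)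
Product: 13 [2-(methoxymethyl)pyrrolidin-1-yl][5,7,8-trimethoxy-6-(propan-2-yl)-3,4-dihydronaphthalen-1-yl]methanone
Conditions: CO (1 atm), Pd(OAc)2 (cat.), dppp (cat.), Et3N, DMF, 60 °C
Reagents that add atoms: carbon monoxide, [C-]#[O+]
Why: Palladium-catalysed aminocarbonylation of an enol triflate (oxidative addition to zerovalent palladium, CO insertion, capture of the acyl complex by the amine) installs C20 and the auxiliary in one step.

Step 8
Reactants: 13 [2-(methoxymethyl)pyrrolidin-1-yl][5,7,8-trimethoxy-6-(propan-2-yl)-3,4-dihydronaphthalen-1-yl]methanone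
Product: 14 [2-(methoxymethyl)pyrrolidin-1-yl][5,7,8-trimethoxy-6-(propan-2-yl)naphthalen-1-yl]methanone
Conditions: DDQ, toluene, 100 °C
Reagents that add atoms: none
Why: Quinone dehydrogenation: hydride loss from benzylic C7, stabilised by the alkoxy-rich ring, and proton loss from C6 aromatise ring B.

Step 9
Reactants: 14 [2-(methoxymethyl)pyrrolidin-1-yl][5,7,8-trimethoxy-6-(propan-2-yl)naphthalen-1-yl]methanone; 15 tert-butyl(3-iodopropoxy)dimethylsilane
Product: 17 [(1R)-1-{3-[tert-butyl(dimethyl)silyl]oxypropyl}-5,7,8-trimethoxy-6-(propan-2-yl)-1,4-dihydronaphthalen-1-yl][2-(methoxymethyl)pyrrolidin-1-yl]methanone, via potassium amide enolate 16 (not isolated)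
Conditions: K, t-BuOH (1 equiv), NH3/THF, −78 °C; piperylene; 15, −78 → −33 °C; NH4Cl
Reagents that add atoms: none
Why: Birch reductive alkylation of a chiral amide: two-electron reduction of the amide-bearing ring (the electron-rich ring C is spared), protonation at C7, then α-alkylation of the enolate at C10. The face is chosen by the metal-chelating methoxymethyl arm of the auxiliary, whose hand is selected to set C10 as R.

Step 10
Reactants: 17 [(1R)-1-{3-[tert-butyl(dimethyl)silyl]oxypropyl}-5,7,8-trimethoxy-6-(propan-2-yl)-1,4-dihydronaphthalen-1-yl][2-(methoxymethyl)pyrrolidin-1-yl]methanone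
Product: 18 [(1R)-1-{3-[tert-butyl(dimethyl)silyl]oxypropyl}-5,7,8-trimethoxy-6-(propan-2-yl)-1,4-dihydronaphthalen-1-yl]methanol
Conditions: BH3·NH3, LiN(iPr)2, THF, 0 °C (gives LiNH2BH3); 17, 0 °C → rt; H2O
Reagents that add atoms: none
Why: LiNH2BH3 reduces tertiary amides, hindered ones included, to primary alcohols by C–N cleavage of the tetrahedral intermediate and reduction of the aldehyde; silyl ether and alkene are inert and quaternary C10 cannot epimerise.

Step 11
Reactants: 18 [(1R)-1-{3-[tert-butyl(dimethyl)silyl]oxypropyl}-5,7,8-trimethoxy-6-(propan-2-yl)-1,4-dihydronaphthalen-1-yl]methanol; 19 2-bromopropanoyl bromide (racemic)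
Product: 20 [(1R)-1-{3-[tert-butyl(dimethyl)silyl]oxypropyl}-5,7,8-trimethoxy-6-(propan-2-yl)-1,4-dihydronaphthalen-1-yl]methyl 2-bromopropanoate (both bromide epimers)
Conditions: pyridine, DMAP (cat.), CH2Cl2, 0 °C
Reagents that add atoms: none
Why: Acylation of the neopentyl primary alcohol by an acid bromide; the bromide-bearing carbon is the future C4 and its configuration is irrelevant.

Step 12
Reactants: 20 [(1R)-1-{3-[tert-butyl(dimethyl)silyl]oxypropyl}-5,7,8-trimethoxy-6-(propan-2-yl)-1,4-dihydronaphthalen-1-yl]methyl 2-bromopropanoate
Product: 23 (5S,10R)-6-bromo-3-{[tert-butyl(dimethyl)silyl]oxy}-11,12,14-trimethoxy-3,4-secoabieta-8,11,13-trien-19,20-olide (C4/C6 epimers), via α-ester radical 21 (not isolated), via C6 radical 22 (not isolated)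
Conditions: CuBr (0.3 equiv), tris(2-pyridylmethyl)amine (0.3 equiv), degassed ClCH2CH2Cl (0.01 M), 80 °C
Reagents that add atoms: none
Why: The CuBr–amine complex (monovalent copper) reversibly abstracts bromine from the activated C4–Br bond to give radical 21 and the divalent copper bromide complex; 21 adds to C5, and the secondary C6 radical 22 takes bromine back from divalent copper, restoring the catalyst. The closest known reaction type is the copper-catalysed atom-transfer radical cyclisation (intramolecular Kharasch addition) of unsaturated α-halo esters to lactones. The one ring closed, the δ-lactone, forms 6-exo-trig; attack at C6 (7-endo) would give a strained bridged ring and both alkene carbons are equally substituted, so the exo path should prevail. The new stereocentre C5 is controlled by C10: the O–CH2 arm stands on one face of ring B and its short reach lets C4 bond to C5 only on that face, so the lactone is cis-fused and the C5 hydrogen ends trans to C20. Heat is required because the ester must turn from its preferred Z conformer into the E conformer before C4 can reach C5. Cyclisation must beat reduction, hydrogen abstraction from the C7 methylene and intermolecular addition; the absence of a hydride donor, high dilution and the low radical concentration set by the halogen-transfer equilibrium should secure this. Halogen abstraction is chemoselective because only the α-carbonyl bromide is activated; the product C6 bromide is an ordinary secondary halide, which makes the closure irreversible. C4 and C6 form as mixtures that steps 15 and 13 erase.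

Step 13
Reactants: 23 (5S,10R)-6-bromo-3-{[tert-butyl(dimethyl)silyl]oxy}-11,12,14-trimethoxy-3,4-secoabieta-8,11,13-trien-19,20-olide
Product: 24 (5S,10R)-3-{[tert-butyl(dimethyl)silyl]oxy}-11,12,14-trimethoxy-3,4-secoabieta-6,8,11,13-tetraen-19,20-olide (C4 epimers)
Conditions: DBU, toluene, 80 °C
Reagents that add atoms: none
Why: E2 dehydrobromination through the more acidic benzylic C7 hydrogen gives the conjugated styrene; both C6 epimers converge and C5 is untouched.

Step 14
Reactants: 24 (5S,10R)-3-{[tert-butyl(dimethyl)silyl]oxy}-11,12,14-trimethoxy-3,4-secoabieta-6,8,11,13-tetraen-19,20-olide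
Product: 25 (5S,10R)-3-bromo-11,12,14-trimethoxy-3,4-secoabieta-6,8,11,13-tetraen-19,20-olide (C4 epimers)
Conditions: Ph3PBr2, CH2Cl2, 0 °C → rt
Reagents that add atoms: triphenylphosphine dibromide, BrP(Br)(c1ccccc1)(c1ccccc1)c1ccccc1
Why: Direct conversion of a silyl ether into a bromide: the ether oxygen attacks phosphorus with loss of the silyl bromide, and bromide displaces triphenylphosphine oxide from the primary alkoxyphosphonium ion (SN2).

Step 15
Reactants: 25 (5S,10R)-3-bromo-11,12,14-trimethoxy-3,4-secoabieta-6,8,11,13-tetraen-19,20-olide
Product: 27 (4S,5R,10R)-11,12,14-trimethoxyabieta-6,8,11,13-tetraen-19,20-olide, via potassium lactone enolate 26 (not isolated)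
Conditions: KN(SiMe3)2, THF, −78 °C → rt
Reagents that add atoms: none
Why: Intramolecular enolate alkylation (6-exo-tet) forms C3–C4 and closes ring A; the planar enolate erases the C4 mixture, and the chain on C10 can reach C4 only from the face that gives the 2-oxabicyclo[3.3.1]nonanone, so C18 ends α and C4 is S. The C5 descriptor changes from S to R only because the priorities change.

Step 16
Reactants: 27 (4S,5R,10R)-11,12,14-trimethoxyabieta-6,8,11,13-tetraen-19,20-olide
Product: 28 (4S,5R,10R)-12-methoxy-11,14-dioxoabieta-6,8,12-trien-19,20-olide
Conditions: (NH4)2Ce(NO3)6, MeCN/H2O, 0 °C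
Reagents that add atoms: water, O
Why: Oxidative demethylation by tetravalent cerium: water attacks the arene radical cation at C11 and C14 with loss of methanol to give the para-quinone, and the C12 ether survives as a vinylogous ester.

Step 17
Reactants: 28 (4S,5R,10R)-12-methoxy-11,14-dioxoabieta-6,8,12-trien-19,20-olide
Product: 29 (4S,5R,10R)-12-hydroxy-11,14-dioxoabieta-6,8,12-trien-19,20-olide
Conditions: BCl3, CH2Cl2, −78 → 0 °C; H2O
Reagents that add atoms: none
Why: Lewis-acid ether cleavage: boron chelates between the C11 carbonyl and O12 and chloride removes the methyl group; the cold aprotic conditions should spare the lactone, the alkene and the C5 hydrogen.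

Step 18
Reactants: 29 (4S,5R,10R)-12-hydroxy-11,14-dioxoabieta-6,8,12-trien-19,20-olide
Product: 30 (4S,5R,10R)-12-acetoxy-11,14-dioxoabieta-6,8,12-trien-19,20-olide
Conditions: Ac2O, pyridine, DMAP (cat.), CH2Cl2, 0 °C → rt
Reagents that add atoms: acetic anhydride, CC(=O)OC(C)=O
Why: O-acylation of the acidic hydroxyquinone (a vinylogous carboxylic acid) gives the enol acetate under mild conditions.

## Compound list

1 | 1,2,4-trimethoxybenzene | COc1ccc(OC)c(OC)c1 | starting material
2 | acetone | CC(C)=O | starting material
3 | (2,3,6-trimethoxyphenyl)lithium | COc1ccc(OC)c([Li])c1OC | intermediate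
4 | 2-(2,3,6-trimethoxyphenyl)propan-2-ol | COc1ccc(OC)c(C(C)(C)O)c1OC | intermediate
5 | 1,2,4-trimethoxy-3-(propan-2-yl)benzene | COc1ccc(OC)c(C(C)C)c1OC | intermediate
6 | succinic anhydride | O=C1CCC(=O)O1 | starting material
7 | 4-oxo-4-[2,4,5-trimethoxy-3-(propan-2-yl)phenyl]butanoic acid | COc1cc(C(=O)CCC(=O)O)c(OC)c(C(C)C)c1OC | intermediate
8 | 4-[2,4,5-trimethoxy-3-(propan-2-yl)phenyl]butanoic acid | COc1cc(CCCC(=O)O)c(OC)c(C(C)C)c1OC | intermediate
9 | 5,7,8-trimethoxy-6-(propan-2-yl)-3,4-dihydronaphthalen-1(2H)-one | COc1c(C(C)C)c(OC)c2CCCC(=O)c2c1OC | intermediate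
10 | potassium 5,7,8-trimethoxy-6-(propan-2-yl)-3,4-dihydronaphthalen-1-olate | COc1c(C(C)C)c(OC)c2CCC=C([O-])c2c1OC.[K+] | intermediate
11 | 5,7,8-trimethoxy-6-(propan-2-yl)-3,4-dihydronaphthalen-1-yl trifluoromethanesulfonate | COc1c(C(C)C)c(OC)c2CCC=C(OS(=O)(=O)C(F)(F)F)c2c1OC | intermediate
12 | 2-(methoxymethyl)pyrrolidine (enantiopure; configuration of the auxiliary not encoded in the SMILES of 12–14, 16, 17 or F4) | COCC1CCCN1 | starting material
13 | [2-(methoxymethyl)pyrrolidin-1-yl][5,7,8-trimethoxy-6-(propan-2-yl)-3,4-dihydronaphthalen-1-yl]methanone | COc1c(C(C)C)c(OC)c2CCC=C(C(=O)N3CCCC3COC)c2c1OC | intermediate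
14 | [2-(methoxymethyl)pyrrolidin-1-yl][5,7,8-trimethoxy-6-(propan-2-yl)naphthalen-1-yl]methanone | COc1c(C(C)C)c(OC)c2cccc(C(=O)N3CCCC3COC)c2c1OC | intermediate
15 | tert-butyl(3-iodopropoxy)dimethylsilane | CC(C)(C)[Si](C)(C)OCCCI | starting material
16 | potassium amide enolate (C10=C20) of the 1,4-dihydronaphthalene from 14 | COc1c(C(C)C)c(OC)c2CC=CC(=C([O-])N3CCCC3COC)c2c1OC.[K+] | intermediate
17 | [(1R)-1-{3-[tert-butyl(dimethyl)silyl]oxypropyl}-5,7,8-trimethoxy-6-(propan-2-yl)-1,4-dihydronaphthalen-1-yl][2-(methoxymethyl)pyrrolidin-1-yl]methanone | COc1c(C(C)C)c(OC)c2CC=C[C@](C(=O)N3CCCC3COC)(CCCO[Si](C)(C)C(C)(C)C)c2c1OC | intermediate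
18 | [(1R)-1-{3-[tert-butyl(dimethyl)silyl]oxypropyl}-5,7,8-trimethoxy-6-(propan-2-yl)-1,4-dihydronaphthalen-1-yl]methanol | COc1c(C(C)C)c(OC)c2CC=C[C@](CO)(CCCO[Si](C)(C)C(C)(C)C)c2c1OC | intermediate
19 | 2-bromopropanoyl bromide (racemic) | CC(Br)C(=O)Br | starting material
20 | [(1R)-1-{3-[tert-butyl(dimethyl)silyl]oxypropyl}-5,7,8-trimethoxy-6-(propan-2-yl)-1,4-dihydronaphthalen-1-yl]methyl 2-bromopropanoate (both bromide epimers) | COc1c(C(C)C)c(OC)c2CC=C[C@](COC(=O)C(C)Br)(CCCO[Si](C)(C)C(C)(C)C)c2c1OC | intermediate
21 | α-ester (C4) radical derived from 20 | COc1c(C(C)C)c(OC)c2CC=C[C@](COC(=O)[CH]C)(CCCO[Si](C)(C)C(C)(C)C)c2c1OC | intermediate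
22 | C6 radical of the cyclised cis-fused lactone | COc1c(C(C)C)c(OC)c2C[CH][C@H]3C(C)C(=O)OC[C@@]3(CCCO[Si](C)(C)C(C)(C)C)c2c1OC | intermediate
23 | (5S,10R)-6-bromo-3-{[tert-butyl(dimethyl)silyl]oxy}-11,12,14-trimethoxy-3,4-secoabieta-8,11,13-trien-19,20-olide (C4/C6 epimers) | COc1c(C(C)C)c(OC)c2CC(Br)[C@H]3C(C)C(=O)OC[C@@]3(CCCO[Si](C)(C)C(C)(C)C)c2c1OC | intermediate
24 | (5S,10R)-3-{[tert-butyl(dimethyl)silyl]oxy}-11,12,14-trimethoxy-3,4-secoabieta-6,8,11,13-tetraen-19,20-olide (C4 epimers) | COc1c(C(C)C)c(OC)c2C=C[C@H]3C(C)C(=O)OC[C@@]3(CCCO[Si](C)(C)C(C)(C)C)c2c1OC | intermediate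
25 | (5S,10R)-3-bromo-11,12,14-trimethoxy-3,4-secoabieta-6,8,11,13-tetraen-19,20-olide (C4 epimers) | COc1c(C(C)C)c(OC)c2C=C[C@H]3C(C)C(=O)OC[C@@]3(CCCBr)c2c1OC | intermediate
26 | potassium lactone enolate (C4=C19) of 25 | COc1c(C(C)C)c(OC)c2C=C[C@H]3C(C)=C([O-])OC[C@@]3(CCCBr)c2c1OC.[K+] | intermediate
27 | (4S,5R,10R)-11,12,14-trimethoxyabieta-6,8,11,13-tetraen-19,20-olide | COc1c(C(C)C)c(OC)c2c(c1OC)[C@]13CCC[C@](C)(C(=O)OC1)[C@@H]3C=C2 | intermediate
28 | (4S,5R,10R)-12-methoxy-11,14-dioxoabieta-6,8,12-trien-19,20-olide | COC1=C(C(C)C)C(=O)C2=C(C1=O)[C@]13CCC[C@](C)(C(=O)OC1)[C@@H]3C=C2 | intermediate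
29 | (4S,5R,10R)-12-hydroxy-11,14-dioxoabieta-6,8,12-trien-19,20-olide | OC1=C(C(C)C)C(=O)C2=C(C1=O)[C@]13CCC[C@](C)(C(=O)OC1)[C@@H]3C=C2 | intermediate
30 | (4S,5R,10R)-12-acetoxy-11,14-dioxoabieta-6,8,12-trien-19,20-olide | CC(=O)OC1=C(C(C)C)C(=O)C2=C(C1=O)[C@]13CCC[C@](C)(C(=O)OC1)[C@@H]3C=C2 | target

## Step count and least certain steps

Total: 18 steps. Longest linear sequence: 18 steps, from 1 to 30; 2, 6, 12, 15 and 19 enter as purchased materials.

Step 12 (key step). The ester must reach its less stable conformer, so closure is slow. Hydrogen abstraction from the doubly activated C7 methylene, intermolecular addition, or stalling of the catalyst as divalent copper accumulates may outrun it. The fallback removes the ester from the tether.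
- It sets out from 18. Bromoacetalisation with ethyl 1-propenyl ether and N-bromosuccinimide (CH2Cl2, −40 °C) would give the mixed bromoacetal, 2-bromo-1-ethoxypropyl ether of 18, F1.
- Its flexible acetal tether should allow a fast 6-exo radical closure with Bu3SnH and AIBN in refluxing toluene (haloacetal radical cyclisation) to the cis-fused cyclic acetal, (5S,10R)-19-ethoxy-19,20-epoxy-3-silyloxy-11,12,14-trimethoxy-3,4-secoabieta-8,11,13-triene, F2.
- Oxidation of the acetal with mCPBA and BF3·OEt2 would give the saturated lactone, (5S,10R)-3-{[tert-butyl(dimethyl)silyl]oxy}-11,12,14-trimethoxy-3,4-secoabieta-8,11,13-trien-19,20-olide, F3.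
- Dehydrogenation with DDQ (hydride loss from C7, proton loss from C6; quaternary C10 rules out a naphthalene) would come back to the route at 24.

Step 9. Facial selectivity may be poor, because the enolate next to the peri methoxy group need not follow the simple benzamide model; a methoxy group may be lost reductively, or alkylation may occur at C6. The fallback avoids the dissolving metal and step 8. It sets out from 13: γ-deprotonation at C6 with LiN(iPr)2 in THF at −78 °C would give the lithium dienolate, lithium amide enolate of the 1,4-dihydronaphthalene, F4. α-Alkylation of this extended enolate with 15 would come back at 17, the face again being set by the auxiliary (either enantiomer of which is available; the one that furnishes 10R here is used).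

Step 10. Hydride addition to the very hindered amide carbonyl may be incomplete, or C–O cleavage may replace C–N cleavage and give the tertiary amine. The fallback is a two-stage reduction from 17: Cp2Zr(H)Cl in THF at rt should stop at the aldehyde, (1R)-1-{3-[tert-butyl(dimethyl)silyl]oxypropyl}-5,7,8-trimethoxy-6-(propan-2-yl)-1,4-dihydronaphthalene-1-carbaldehyde, F5, with release of the auxiliary. NaBH4 in MeOH would then come back at 18.

Step 14. Bromine or HBr equivalents may add across the electron-rich styrene, or silyl transfer to phosphorus may be sluggish. The fallback separates deprotection and activation, from 24.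
- Bu4NF in THF would give the alcohol, (5S,10R)-3-hydroxy-11,12,14-trimethoxy-3,4-secoabieta-6,8,11,13-tetraen-19,20-olide, F6.
- I2, PPh3 and imidazole (Appel-type iodination) would give the iodide, (5S,10R)-3-iodo-11,12,14-trimethoxy-3,4-secoabieta-6,8,11,13-tetraen-19,20-olide, F7.
- KN(SiMe3)2 would close ring A through the potassium lactone enolate of the iodide, F8, coming back at 27.

Step 16. Oxidation may take the ortho pair C11/C12 in place of the para pair, or water or nitrate may attack the radical cation at the styrene. The fallback drops the single-electron oxidant. It sets out from 27: BBr3 (CH2Cl2, −78 °C → rt) would cleave all three ethers to the triol, (4S,5R,10R)-11,12,14-trihydroxyabieta-6,8,11,13-tetraen-19,20-olide, F9. Stirring F9 under air should oxidise it to the hydroxy-para-quinone, coming back at 29 and bypassing steps 16 and 17.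

## Further compounds

F1 | step 12 | mixed bromoacetal: (1R)-1-{[(2-bromo-1-ethoxypropoxy)methyl]}-1-{3-[tert-butyl(dimethyl)silyl]oxypropyl}-5,7,8-trimethoxy-6-(propan-2-yl)-1,4-dihydronaphthalene | COc1c(C(C)C)c(OC)c2CC=C[C@](COC(OCC)C(C)Br)(CCCO[Si](C)(C)C(C)(C)C)c2c1OC
F2 | step 12 | cis-fused cyclic acetal: (5S,10R)-19-ethoxy-19,20-epoxy-3-{[tert-butyl(dimethyl)silyl]oxy}-11,12,14-trimethoxy-3,4-secoabieta-8,11,13-triene | COc1c(C(C)C)c(OC)c2CC[C@H]3C(C)C(OCC)OC[C@@]3(CCCO[Si](C)(C)C(C)(C)C)c2c1OC
F3 | step 12 | (5S,10R)-3-{[tert-butyl(dimethyl)silyl]oxy}-11,12,14-trimethoxy-3,4-secoabieta-8,11,13-trien-19,20-olide | COc1c(C(C)C)c(OC)c2CC[C@H]3C(C)C(=O)OC[C@@]3(CCCO[Si](C)(C)C(C)(C)C)c2c1OC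
F4 | step 9 | lithium amide enolate (C10=C20) of the 1,4-dihydronaphthalene from 13 | COc1c(C(C)C)c(OC)c2CC=CC(=C([O-])N3CCCC3COC)c2c1OC.[Li+]
F5 | step 10 | (1R)-1-{3-[tert-butyl(dimethyl)silyl]oxypropyl}-5,7,8-trimethoxy-6-(propan-2-yl)-1,4-dihydronaphthalene-1-carbaldehyde | COc1c(C(C)C)c(OC)c2CC=C[C@](C=O)(CCCO[Si](C)(C)C(C)(C)C)c2c1OC
F6 | step 14 | (5S,10R)-3-hydroxy-11,12,14-trimethoxy-3,4-secoabieta-6,8,11,13-tetraen-19,20-olide | COc1c(C(C)C)c(OC)c2C=C[C@H]3C(C)C(=O)OC[C@@]3(CCCO)c2c1OC
F7 | step 14 | (5S,10R)-3-iodo-11,12,14-trimethoxy-3,4-secoabieta-6,8,11,13-tetraen-19,20-olide | COc1c(C(C)C)c(OC)c2C=C[C@H]3C(C)C(=O)OC[C@@]3(CCCI)c2c1OC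
F8 | step 14 | potassium lactone enolate (C4=C19) of F7 | COc1c(C(C)C)c(OC)c2C=C[C@H]3C(C)=C([O-])OC[C@@]3(CCCI)c2c1OC.[K+]
F9 | step 16 | (4S,5R,10R)-11,12,14-trihydroxyabieta-6,8,11,13-tetraen-19,20-olide | Oc1c(C(C)C)c(O)c2c(c1O)[C@]13CCC[C@](C)(C(=O)OC1)[C@@H]3C=C2
A1 | alternative 1 | methyl 1-[(4S)-4-cyano-4-methylhex-5-en-1-yl]-3,5,6-trimethoxy-4-(propan-2-yl)-1,2-dihydrocyclobutabenzene-1-carboxylate | COc1c(C(C)C)c(OC)c2CC(C(=O)OC)(CCC[C@](C)(C#N)C=C)c2c1OC
A2 | alternative 1 | methyl (4S,5S,10R)-4-cyano-11,12,14-trimethoxy-19-norabieta-8,11,13-trien-20-oate | COc1c(C(C)C)c(OC)c2c(c1OC)[C@@]3(C(=O)OC)CCC[C@](C)(C#N)[C@@H]3CC2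
A3 | alternative 2 | podocarpic acid (12-hydroxypodocarpa-8,11,13-trien-19-oic acid) | Oc1ccc2c(c1)[C@@]1(C)CCC[C@](C)(C(=O)O)[C@@H]1CC2
A4 | alternative 2 | methyl 11-(diethylsilyloxy)-12-(propan-2-yloxy)abieta-8,11,13-trien-19-oate | CC[SiH](CC)Oc1c(OC(C)C)c(C(C)C)cc2c1[C@@]1(C)CCC[C@](C)(C(=O)OC)[C@@H]1CC2
A5 | alternative 2 | cyclic diethylsilyl ether bridging O11 and C20 of methyl 12-(propan-2-yloxy)abieta-8,11,13-trien-19-oate | CC[Si]1(CC)Oc2c(OC(C)C)c(C(C)C)cc3c2[C@@]4(C1)CCC[C@](C)(C(=O)OC)[C@@H]4CC3
A6 | alternative 3 | 2-{2-[1-(benzyloxymethyl)-4-oxocyclohexa-2,5-dien-1-yl]-3,4,6-trimethoxy-5-(propan-2-yl)phenyl}acetaldehyde | COc1c(C(C)C)c(OC)c(CC=O)c(c1OC)C1(COCc2ccccc2)C=CC(=O)C=C1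
A7 | alternative 3 | cis-fused tricyclic 1,4-diketone, (5R,10R) in abietane numbering (C3 and C6 ketones, C1=C2 alkene, benzyloxymethyl on C10, C5 hydrogen cis to C20) | COc1c(C(C)C)c(OC)c2CC(=O)[C@@H]3CC(=O)C=C[C@]3(COCc4ccccc4)c2c1OC
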